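I had 4 questions to answer about 3 flasks, set out here.

    partner + tight pair → target (k1 = 77000 L mol⁻¹ h⁻¹)
    tight pair ⇌ loose pair (K2 = 0.37, k2 = 8.8 h⁻¹)
    2 partner → homo dimer (k3 = 18 L mol⁻¹ h⁻¹)
    substrate ⇌ tight pair (K4 = 1.0 × 10⁻⁴, k4 = 0.0098 h⁻¹)
    partner + loose pair → isomer of the product (k5 = 51000 L mol⁻¹ h⁻¹)

| setting | Monday's | Friday's | Tuesday's |
|---|---|---|---|
| substrate | 0.010 M | 0.010 M | 0.010 M (fed, over 30 h) |
| partner | 1.50 equiv (fed, over 30 h) | 1.50 equiv | 1.50 equiv |
| time | 50 h | 50 h | 50 h |
| remark | all else is in the flask from the start; the feed brings no volume worth counting | everything together at the start | all else is in the flask from the start; the feed brings no volume worth counting |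

- the flask with the highest amount of target, in percent of the substrate charged ("all alike" if they lie within 1.5 percentage points) (Monday's / Friday's / Tuesday's / all alike)
- final target, as a percentage of the substrate charged, in Monday's
- final target, as a percentage of the substrate charged, in Friday's
- final target, as a percentage of the substrate charged, in Tuesday's

Bench note on Monday's: I reckoned the fraction of substrate left, not the target made. Substrate opened to the tight pair at 0.0098 h⁻¹. The tight pair fell back at 98.0 h⁻¹ or met partner, of concentration p. The step to loose pair, at 8.8 h⁻¹, was slower than the return, so I dropped it from this estimate. Dividing the return constant by 77000 L mol⁻¹ h⁻¹ gave the half-capture level p*, the partner concentration at which a tight pair is as likely to become target as to fall back: 0.00127 M. The captured share is φ = p/(p + p*), so substrate falls pseudo-first-order with constant 0.0098 h⁻¹ times φ.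

For Monday's, I set dimerisation equal to the feed, which gave p = 0.00373 M and φ = 74.5 %, and I used that share for the whole feed, although partner started from nothing. Counting dimerisation as its sole loss after the feed, I reckoned partner at 0.00101 M by 50 h, where φ = 44.3 %. I averaged those two shares over the last stretch, and my estimate was 71.5 % of the substrate left and 28.5 % target.

Watch p against p*. By this count Monday's crossed it at 44.4 h, later than Friday's and Tuesday's at 20.0 h, and by then Tuesday's had 66.7 % of its substrate in. So I ranked them Monday's, Friday's, Tuesday's, and warned against hurrying Monday's partner feed.

The forecast also named Monday's, with 26 % for Monday's, 16.5 % for Friday's and 9.5 % for Tuesday's, its Monday's figure lower than mine, holding of partner that “feeding it keeps it alive through the run”.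

Monday's gave most, 25.0 % against my 28.5 %, with 16.6 % in Friday's and 9.45 % in Tuesday's. Put into φ, Monday's mean partner over the first 30 h, 0.00286 M, gave 69.2 %, which by my reckoning left 81.6 % of the substrate; Monday's held 82.0 % at 30.0 h.

In the neighbour flask, Tuesday's recipe at 0.040 M substrate, dimerisation alone brought partner to p* at 21.4 h, close to Tuesday's. That count leaves capture out, and at p* capture in the neighbour flask drew 1.40 × 10⁻⁴ M h⁻¹, more than dimerisation's 5.83 × 10⁻⁵ M h⁻¹, while in Tuesday's it drew 3.26 × 10⁻⁵ M h⁻¹, so I expected the neighbour flask to lose its last partner sooner and to end below Tuesday's 9.45 %. The neighbour flask gave 4.76 %, with 0 % of its partner left.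

(The rate constants are made up; no experiment stands behind them.)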